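**Retrosynthetic overview** (target numbering: ring C1 bears CO2Me, ring C10 bears the acetoxymethylidene carbon C11)
1. Target 28 ⇐ fused enol lactone 26 by KOMe, then Ac2O: the five-membered lactone ties the C11 oxygen to the C1 carboxyl and so fixes the (Z)-enol acetate and the (E)-dienoate.
2. 26 ⇐ macrocyclic alcohol 24 by 1,4-elimination ⇐ ring-closing metathesis (C3=C4) of 23 ⇐ α-aldol of butenolide 20 with acrolein (C1–C2).
3. Key bond C10–C11: butenolide 20 ⇐ ynal 19 + formaldehyde by a carbene-catalysed homoenolate annulation, which joins the ynal β-carbon and a carbonyl carbon, both normally electrophilic.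
4. 19 ⇐ iodide 15 + 1,3-dilithiopropyne + DMF; the furan comes from a B-alkyl Suzuki coupling on a vinyl group; C6/C7 come from an enantioselective Ireland–Claisen rearrangement of propanoate 8.
5. Ring order: five-membered butenolide first (step 9), ten-membered carbocycle second (step 11); the butenolide is opened in the last step.

Assumption: the (R,R)-diazaborolidine controller of step 4 is taken to give the (2S,3S) acid; if the sense of induction is the opposite, its (S,S)-enantiomer is used and nothing else changes.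

**Step 1**
Reactants: 1 1-bromo-3-methylbut-2-ene; 2 ethynylmagnesium bromide
Product: 3 5-methylhex-4-en-1-yne
Conditions: CuCl (5 mol%), THF, 0 °C → rt (2 in excess)
Reagents that add atoms: none
Why: Copper-catalysed SN2 coupling of the alkynyl Grignard reagent with the primary allylic bromide gives the skipped enyne, attack at the unhindered CH2 terminus being favoured over the tertiary SN2′ position.

**Step 2**
Reactants: 3 5-methylhex-4-en-1-yne
Product: 6 (2E)-3,6-dimethylhepta-2,5-dien-1-ol, via alkenyldimethylalane 4 (not isolated), via lithium alkenylaluminate 5 (not isolated)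
Conditions: Me3Al (2 equiv), Cp2ZrCl2 (25 mol%), CH2Cl2, rt; n-BuLi, THF, −78 °C; (CH2O)n, −78 °C → rt; aq. HCl
Reagents that add atoms: trimethylaluminium, C[Al](C)C; formaldehyde (from paraformaldehyde), C=O
Why: Negishi zirconium-catalysed carboalumination adds methyl and aluminium syn across the terminal alkyne (methyl to the internal carbon), so hydroxymethylation of the derived aluminate gives only the (E)-trisubstituted allylic alcohol.

**Step 3**
Reactants: 6 (2E)-3,6-dimethylhepta-2,5-dien-1-ol; 7 propanoyl chloride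
Product: 8 (2E)-3,6-dimethylhepta-2,5-dien-1-yl propanoate
Conditions: Et3N, DMAP (cat.), CH2Cl2, 0 °C
Reagents that add atoms: none
Why: DMAP-catalysed acylation of the primary alcohol by the acid chloride (nucleophilic acyl substitution).

**Step 4**
Reactants: 8 (2E)-3,6-dimethylhepta-2,5-dien-1-yl propanoate
Product: 10 (2S,3S)-3-ethenyl-2,3,6-trimethylhept-5-enoic acid, via boron ketene acetal 9 (not isolated)
Conditions: (4R,5R)-2-bromo-4,5-diphenyl-1,3-bis{[3,5-bis(trifluoromethyl)phenyl]sulfonyl}-1,3,2-diazaborolidine (1.2 equiv), Et3N, toluene–hexane, −78 → −20 °C; aqueous work-up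
Reagents that add atoms: none
Why: Corey's enantioselective Ireland–Claisen rearrangement, in which soft enolisation with the chiral bromoborane and Et3N in toluene–hexane gives the E(O) boron enolate (α-methyl cis to the allyloxy oxygen), the chair transition state of the (E)-allyl ester fixes the relative configuration and the controller selects the enolate face, setting the quaternary C3 and the tertiary C2 (future C6 and C7) together.

**Step 5**
Reactants: 10 (2S,3S)-3-ethenyl-2,3,6-trimethylhept-5-enoic acid
Product: 11 (2S,3S)-3-ethenyl-2,3,6-trimethylhept-5-en-1-ol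
Conditions: LiAlH4, Et2O, 0 °C → rt
Reagents that add atoms: none
Why: Hydride reduction of the carboxylic acid to the primary alcohol, with no stereocentre touched.

**Step 6**
Reactants: 11 (2S,3S)-3-ethenyl-2,3,6-trimethylhept-5-en-1-ol; 12 3-bromofuran
Product: 14 (2S,3R)-3-[2-(furan-3-yl)ethyl]-2,3,6-trimethylhept-5-en-1-ol, via bis-boryl hydroboration adduct 13 (not isolated)
Conditions: 9-BBN (2.2 equiv), THF, rt → 50 °C; then 12, PdCl2(dppf) (dichloro[1,1′-bis(diphenylphosphino)ferrocene]palladium, 5 mol%), aq. K3PO4, DMF, 60 °C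
Reagents that add atoms: none
Why: 9-BBN hydroborates only the monosubstituted vinyl group (the trisubstituted prenyl olefin is far slower, and the hydroxyl takes up one equivalent as a borinate), and B-alkyl Suzuki–Miyaura coupling with 3-bromofuran then installs the 2-(furan-3-yl)ethyl chain.

**Step 7**
Reactants: 14 (2S,3R)-3-[2-(furan-3-yl)ethyl]-2,3,6-trimethylhept-5-en-1-ol
Product: 15 3-[(3R,4S)-5-iodo-3,4-dimethyl-3-(3-methylbut-2-en-1-yl)pentyl]furan
Conditions: I2, PPh3, imidazole, CH2Cl2, 0 °C
Reagents that add atoms: iodine, II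
Why: Appel-type iodination, in which iodide displaces the oxyphosphonium of the primary alcohol by SN2 without touching the adjacent stereocentre.

**Step 8**
Reactants: 15 3-[(3R,4S)-5-iodo-3,4-dimethyl-3-(3-methylbut-2-en-1-yl)pentyl]furan; 16 propyne
Product: 19 (6R,7R)-7-[2-(furan-3-yl)ethyl]-6,7,10-trimethylundec-9-en-2-ynal, via 1,3-dilithiopropyne 17 (not isolated), via lithium acetylide 18 (not isolated)
Conditions: 16, n-BuLi (2 equiv), TMEDA, THF–hexane, −78 → 0 °C; 15, DMPU, −78 °C → rt; DMF, 0 °C; reverse quench into aq. KH2PO4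
Reagents that add atoms: N,N-dimethylformamide, CN(C)C=O
Why: 1,3-Dilithiopropyne is alkylated at its sp3 carbon by the primary iodide (SN2) and the lithium acetylide that remains is formylated by DMF, the hemiaminal collapsing on buffered work-up to the ynal.

**Step 9 (key step)**
Reactants: 19 (6R,7R)-7-[2-(furan-3-yl)ethyl]-6,7,10-trimethylundec-9-en-2-ynal
Product: 20 4-{(3R,4R)-4-[2-(furan-3-yl)ethyl]-3,4,7-trimethyloct-6-en-1-yl}furan-2(5H)-one
Conditions: IMes·HCl (1,3-dimesitylimidazolium chloride, 15 mol%), DBU (15 mol%), LiCl (1 equiv), (CH2O)n (2 equiv), THF, 40 °C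
Reagents that add atoms: formaldehyde (from paraformaldehyde), C=O
Why: Proposed new method: the carbene adds to the ynal aldehyde to give a Breslow-type allenol whose β-carbon (future C10, normally the electrophilic end of the ynal) attacks formaldehyde (future C11), and tautomerisation to the β-(oxidomethyl)enoyl azolium followed by O-acylation closes the butenolide and releases the carbene; the closest known reaction type is the carbene/LiCl-catalysed conjugate-umpolung [3+2] annulation of ynals with activated ketones to butenolides, together with homoenolate additions of enals to aldehydes that give γ-butyrolactones.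

**Step 10**
Reactants: 20 4-{(3R,4R)-4-[2-(furan-3-yl)ethyl]-3,4,7-trimethyloct-6-en-1-yl}furan-2(5H)-one; 21 prop-2-enal (acrolein)
Product: 23 4-{(3R,4R)-4-[2-(furan-3-yl)ethyl]-3,4,7-trimethyloct-6-en-1-yl}-3-(1-hydroxyprop-2-en-1-yl)furan-2(5H)-one (both carbinol epimers), via lithium furan-2-olate 22 (not isolated)
Conditions: LiN(i-Pr)2 (LDA), THF, −78 °C; 21, −78 °C; AcOH quench
Reagents that add atoms: none
Why: Deprotonation at C5 of the butenolide gives the 2-oxidofuran dienolate, which under kinetic control at −78 °C adds through its α-carbon (future C1) 1,2 to acrolein (aldol reaction of a lithium butenolide dienolate), the new carbinol centre being an epimer mixture that is erased in step 12.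

**Step 11**
Reactants: 23 aldol adduct (both carbinol epimers)
Product: 24 (6R,7R,9Z)-7-[2-(furan-3-yl)ethyl]-11-hydroxy-6,7-dimethyl-4,5,6,7,8,11-hexahydrocyclodeca[c]furan-1(3H)-one (C11 epimers)
Conditions: second-generation Grubbs catalyst (10 mol%), 1,4-benzoquinone (20 mol%), toluene (1 mM), 80 °C
Reagents that add atoms: none
Why: Ring-closing metathesis, in which the ruthenium carbene loads at the monosubstituted vinyl carbinol and closes on the prenyl olefin with loss of 2-methylpropene, the cis-tetrasubstituted butenolide bond and the quaternary carbon holding the two arms together so that the ten-membered ring forms with the less strained (Z) olefin (future C3=C4).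

**Step 12**
Reactants: 24 macrocyclic allylic alcohol
Product: 26 (6R,7R,9Z,11E)-7-[2-(furan-3-yl)ethyl]-6,7-dimethyl-5,6,7,8-tetrahydrocyclodeca[c]furan-1(4H)-one (C3=C3a and C11=C11a double bonds), via allylic acetate 25 (not isolated)
Conditions: Ac2O, Et3N, DMAP (cat.), CH2Cl2, 0 °C; then DBU, 0 °C → rt
Reagents that add atoms: none
Why: Acetylation makes the hydroxyl a leaving group, and base-mediated vinylogous E1cB (1,4-) elimination through the 2-oxidofuran gives the 3-ylidene-furan-2(3H)-one, the ten-membered ring allowing only the exocyclic olefin geometry in which C10 of the lactone numbering is cis to C3a (future C3 cis to C10, trans to the carboxyl).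

**Step 13**
Reactants: 26 fused enol lactone
Product: 28 methyl (1E,3Z,6R,7R,10Z)-10-[(acetyloxy)methylidene]-6-[2-(furan-3-yl)ethyl]-6,7-dimethylcyclodeca-1,3-diene-1-carboxylate, via potassium enolate 27 (not isolated)
Conditions: KOMe (1.05 equiv), 18-crown-6, THF, −78 °C; then Ac2O, −78 °C
Reagents that add atoms: potassium methoxide, [K+].C[O-]; acetic anhydride, CC(=O)OC(C)=O
Why: Proposed new method: methoxide attacks the activated enol-lactone carbonyl (acyl substitution) and releases the aldehyde enolate, whose oxygen is still cis to C1 because both sat in the five-membered ring, and O-acetylation at −78 °C traps this geometry as the (Z)-enol acetate while the new methyl ester stays trans to C3; the closest known reaction type is the cleavage of enol esters by MeLi or alkoxides to geometrically defined enolates and their O-acylation with Ac2O.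

**Compound list**
1 | 1-bromo-3-methylbut-2-ene (prenyl bromide) | CC(C)=CCBr | starting material
2 | ethynylmagnesium bromide | C#C[Mg]Br | starting material
3 | 5-methylhex-4-en-1-yne | CC(C)=CCC#C | intermediate
4 | [(1E)-2,5-dimethylhexa-1,4-dien-1-yl]dimethylalane | C[Al](C)/C=C(\C)CC=C(C)C | intermediate (not isolated)
5 | lithium butyl[(1E)-2,5-dimethylhexa-1,4-dien-1-yl]dimethylaluminate | [Li+].CCCC[Al-](C)(C)/C=C(\C)CC=C(C)C | intermediate (not isolated)
6 | (2E)-3,6-dimethylhepta-2,5-dien-1-ol | OC/C=C(\C)CC=C(C)C | intermediate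
7 | propanoyl chloride | CCC(Cl)=O | starting material
8 | (2E)-3,6-dimethylhepta-2,5-dien-1-yl propanoate | CCC(=O)OC/C=C(\C)CC=C(C)C | intermediate
9 | E(O) boron ketene acetal of 8 with the (4R,5R)-diazaborolidin-2-yl group on oxygen (α-methyl cis to the allyloxy oxygen) | C/C=C(\OC/C=C(\C)CC=C(C)C)OB1N([C@H](c2ccccc2)[C@@H](c2ccccc2)N1S(=O)(=O)c1cc(cc(c1)C(F)(F)F)C(F)(F)F)S(=O)(=O)c1cc(cc(c1)C(F)(F)F)C(F)(F)F | intermediate (not isolated)
10 | (2S,3S)-3-ethenyl-2,3,6-trimethylhept-5-enoic acid | CC(C)=CC[C@@](C)(C=C)[C@H](C)C(O)=O | intermediate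
11 | (2S,3S)-3-ethenyl-2,3,6-trimethylhept-5-en-1-ol | CC(C)=CC[C@@](C)(C=C)[C@H](C)CO | intermediate
12 | 3-bromofuran | Brc1ccoc1 | starting material
13 | O,C-bis(9-borabicyclo[3.3.1]nonan-9-yl) hydroboration adduct of 11 | CC(C)=CC[C@@](C)(CCB1C2CCCC1CCC2)[C@H](C)COB1C2CCCC1CCC2 | intermediate (not isolated)
14 | (2S,3R)-3-[2-(furan-3-yl)ethyl]-2,3,6-trimethylhept-5-en-1-ol | CC(C)=CC[C@@](C)(CCc1ccoc1)[C@H](C)CO | intermediate
15 | 3-[(3R,4S)-5-iodo-3,4-dimethyl-3-(3-methylbut-2-en-1-yl)pentyl]furan | CC(C)=CC[C@@](C)(CCc1ccoc1)[C@H](C)CI | intermediate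
16 | propyne | CC#C | starting material
17 | 1,3-dilithiopropyne | [Li]CC#C[Li] | intermediate (not isolated)
18 | lithium (5R,6R)-6-[2-(furan-3-yl)ethyl]-5,6,9-trimethyldec-8-en-1-yn-1-ide | CC(C)=CC[C@@](C)(CCc1ccoc1)[C@H](C)CCC#C[Li] | intermediate (not isolated)
19 | (6R,7R)-7-[2-(furan-3-yl)ethyl]-6,7,10-trimethylundec-9-en-2-ynal | CC(C)=CC[C@@](C)(CCc1ccoc1)[C@H](C)CCC#CC=O | intermediate
20 | 4-{(3R,4R)-4-[2-(furan-3-yl)ethyl]-3,4,7-trimethyloct-6-en-1-yl}furan-2(5H)-one | CC(C)=CC[C@@](C)(CCc1ccoc1)[C@H](C)CCC1=CC(=O)OC1 | intermediate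
21 | prop-2-enal (acrolein) | C=CC=O | starting material
22 | lithium 4-{(3R,4R)-4-[2-(furan-3-yl)ethyl]-3,4,7-trimethyloct-6-en-1-yl}furan-2-olate | [Li+].CC(C)=CC[C@@](C)(CCc1ccoc1)[C@H](C)CCc1coc([O-])c1 | intermediate (not isolated)
23 | 4-{(3R,4R)-4-[2-(furan-3-yl)ethyl]-3,4,7-trimethyloct-6-en-1-yl}-3-(1-hydroxyprop-2-en-1-yl)furan-2(5H)-one (carbinol epimers) | CC(C)=CC[C@@](C)(CCc1ccoc1)[C@H](C)CCC1=C(C(O)C=C)C(=O)OC1 | intermediate
24 | (6R,7R,9Z)-7-[2-(furan-3-yl)ethyl]-11-hydroxy-6,7-dimethyl-4,5,6,7,8,11-hexahydrocyclodeca[c]furan-1(3H)-one (C11 epimers) | O=C1OCC2=C1C(O)/C=C\C[C@@](C)(CCc3ccoc3)[C@H](C)CC2 | intermediate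
25 | 11-O-acetate of 24 | O=C1OCC2=C1C(OC(C)=O)/C=C\C[C@@](C)(CCc3ccoc3)[C@H](C)CC2 | intermediate (not isolated)
26 | (6R,7R,9Z,11E)-7-[2-(furan-3-yl)ethyl]-6,7-dimethyl-5,6,7,8-tetrahydrocyclodeca[c]furan-1(4H)-one | O=C1OC=C2\C1=C/C=C\C[C@@](C)(CCc3ccoc3)[C@H](C)CC2 | intermediate
27 | potassium (Z)-enolate of methyl (1E,3Z,6R,7R)-10-formyl-6-[2-(furan-3-yl)ethyl]-6,7-dimethylcyclodeca-1,3-diene-1-carboxylate | [K+].COC(=O)/C1=C/C=C\C[C@@](C)(CCc2ccoc2)[C@H](C)CC\C1=C\[O-] | intermediate (not isolated)
28 | methyl (1E,3Z,6R,7R,10Z)-10-[(acetyloxy)methylidene]-6-[2-(furan-3-yl)ethyl]-6,7-dimethylcyclodeca-1,3-diene-1-carboxylate | COC(=O)/C1=C/C=C\C[C@@](C)(CCc2ccoc2)[C@H](C)CC\C1=C\OC(C)=O | target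

**Step count:** 13 steps in total; longest linear sequence 13 steps (from 1).

**The three steps most likely to fail**

Step 9. Formaldehyde may consume the carbene, or the base may hydroxymethylate the butenolide product. The fallback sets out from iodide 15 and comes back at butenolide 20; it makes the same lactone through an enolonium-type C1–C10 bond instead. Li2CuCl4-catalysed coupling of 15 with [2-(1,3-dioxolan-2-yl)ethyl]magnesium bromide gives the dioxolane acetal F1. Aqueous acetic acid frees the aldehyde F2. Its pyrrolidine enamine is alkylated at the α-carbon with methyl bromoacetate (Stork alkylation, the bromoester serving as the α-cation of an acetate) to give the methyl 3-formyl ester F3. TsOH in refluxing toluene closes F3 to the enol lactone with loss of methanol and moves the double bond into conjugation, giving 20.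

Step 11. The ten-membered ring must close onto a trisubstituted olefin, so oligomers or the (E)-olefin are possible. The fallback sets out from butenolide 20 and comes back at macrocyclic alcohol 24; it closes the ring at C1–C2 by an intramolecular Claisen acylation instead. OsO4 (cat.)/NaIO4/2,6-lutidine cleaves the prenyl olefin of 20 to the aldehyde F4. Still–Gennari olefination (methyl bis(2,2,2-trifluoroethoxy)phosphorylacetate, KN(SiMe3)2, 18-crown-6, −78 °C) gives the (Z)-enoate F5. LiN(SiMe3)2 (2 equiv, THF, high dilution) forms the butenolide dienolate, which is acylated at C3 by the (Z)-ester to give the macrocyclic 3-acylbutenolide F6; the stable β-dicarbonyl enolate drives the ring closure. NaBH4/CeCl3 then reduces the ketone 1,2 to 24.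

Step 13. The enolate may be protonated, C-acylated or isomerised before it is trapped. The fallback sets out from enol lactone 26 and comes back at target 28. Neutral methanolysis (MeOH, DMAP cat., 0 °C) gives the aldehyde ester F7. Enol acetylation under equilibrating conditions (Ac2O, Et3N, DMAP, CH2Cl2) then gives 28 together with its (E)-enol acetate; the two are separated by chromatography and the unwanted isomer is returned to F7 with K2CO3 in MeOH.

**Further compounds**
F1 | step 9 | 3-[(3R,4R)-7-(1,3-dioxolan-2-yl)-3,4-dimethyl-3-(3-methylbut-2-en-1-yl)heptyl]furan | CC(C)=CC[C@@](C)(CCc1ccoc1)[C@H](C)CCCC1OCCO1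
F2 | step 9 | (5R,6R)-6-[2-(furan-3-yl)ethyl]-5,6,9-trimethyldec-8-enal | CC(C)=CC[C@@](C)(CCc1ccoc1)[C@H](C)CCCC=O
F3 | step 9 | methyl (6R,7R)-3-formyl-7-[2-(furan-3-yl)ethyl]-6,7,10-trimethylundec-9-enoate (C3 epimers) | CC(C)=CC[C@@](C)(CCc1ccoc1)[C@H](C)CCC(C=O)CC(=O)OC
F4 | step 11 | (3R,4R)-3-[2-(furan-3-yl)ethyl]-3,4-dimethyl-6-(5-oxo-2,5-dihydrofuran-3-yl)hexanal | O=CC[C@@](C)(CCc1ccoc1)[C@H](C)CCC1=CC(=O)OC1
F5 | step 11 | methyl (2Z,5R,6R)-5-[2-(furan-3-yl)ethyl]-5,6-dimethyl-8-(5-oxo-2,5-dihydrofuran-3-yl)oct-2-enoate | COC(=O)/C=C\C[C@@](C)(CCc1ccoc1)[C@H](C)CCC1=CC(=O)OC1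
F6 | step 11 | (6R,7R,9Z)-7-[2-(furan-3-yl)ethyl]-6,7-dimethyl-5,6,7,8-tetrahydrocyclodeca[c]furan-1,11(3H,4H)-dione | O=C1OCC2=C1C(=O)/C=C\C[C@@](C)(CCc3ccoc3)[C@H](C)CC2
F7 | step 13 | methyl (1E,3Z,6R,7R)-10-formyl-6-[2-(furan-3-yl)ethyl]-6,7-dimethylcyclodeca-1,3-diene-1-carboxylate (C10 epimers) | COC(=O)/C1=C/C=C\C[C@@](C)(CCc2ccoc2)[C@H](C)CCC1C=O
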